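**Retrosynthetic overview**
1. The caffeate ester on O3 is made last (Steglich coupling, then global desilylation). The 3β-hydroxyl comes from Luche reduction of a 3-oxo-4(15)-ene, reached by allylic oxidation of the C4=C15 methylene, which a Wittig reaction puts on a C4 ketone.
2. The strategy rests on the trans pair 7β-isopropyl / 8α-hydroxyl on C7–C8 of ring B, next to the axial C10 methyl. This is an isopulegol unit, cut at C7–C8 into a C8 aldehyde on the C10 arm and a prenyl group on C5 (type I carbonyl-ene).
3. The ring A keto aldehyde comes from (R)-4-silyloxy-3-methylcyclohexenone: anti vinyl-copper addition (C10), methylenation at C5, isobutenyl-copper addition with α-face protonation (C5), then vinyl hydroboration and oxidation (C8).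
4. The enone comes from 2-methylcyclohex-2-enone by CBS reduction, silylation and allylic oxidation.
5. Ring order: ring A is bought as the cyclohexenone; ring B is closed in step 9.

Key step: step 9

**Remarks on the chemistry**
- Eudesmane numbering (C1–C15) is used throughout; α/β refer to the usual drawing with the C10 methyl β. TBS = tert-butyldimethylsilyl.
- The C3 oxygen is not carried through the ene step. A 3β-alkoxy group beside the C4 ketone would be epimerisable in every enolate step, and enolate oxygenation would enter from the α face. The key-step precursor and product therefore have CH2 at C3, and the 3β-hydroxyl is set later by hydride delivery from the α face.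
- The prenyl group is built by conjugate addition to a C5 methylene ketone so that the C5–H bond forms last. Direct C-alkylation of the C5 enolate should enter anti to the axial C10 methyl, which would place the two arms cis.

**Route**

Step 1
Reactants: 1 2-methylcyclohex-2-en-1-one
Product: 2 (R)-2-methylcyclohex-2-en-1-ol
Conditions: (S)-Me-CBS (10 mol%), BH3·SMe2, THF, −20 °C; MeOH quench
Reagents that add atoms: none
Why: Corey–Bakshi–Shibata reduction, in which the α-methylated alkenyl arm acts as the large group, so the (S)-oxazaborolidine should give the (R)-carbinol (future C1) without 1,4-reduction.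

Step 2
Reactants: 2 (R)-2-methylcyclohex-2-en-1-ol
Product: 3 (R)-tert-butyldimethyl[(2-methylcyclohex-2-en-1-yl)oxy]silane
Conditions: TBSCl, imidazole, DMF, rt
Reagents that add atoms: tert-butyldimethylsilyl chloride CC(C)(C)[Si](C)(C)Cl
Why: Standard silylation of a secondary allylic alcohol; the stereocentre is not touched.

Step 3
Reactants: 3 (R)-tert-butyldimethyl[(2-methylcyclohex-2-en-1-yl)oxy]silane
Product: 4 (R)-4-(tert-butyldimethylsilyloxy)-3-methylcyclohex-2-en-1-one
Conditions: Rh2(cap)4 (1 mol%), t-BuOOH, K2CO3, CH2Cl2, rt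
Reagents that add atoms: tert-butyl hydroperoxide CC(C)(C)OO
Why: Catalytic allylic oxidation (peroxyl-radical hydrogen abstraction, then collapse of the allylic peroxide); the ring CH2 beside the CH= terminus gives the more substituted allyl radical and is less shielded than the silyloxy-bearing C–H, which A(1,2) strain with the methyl holds near the alkene plane, so the carbinol centre should survive.

Step 4
Reactants: 4 (R)-4-(tert-butyldimethylsilyloxy)-3-methylcyclohex-2-en-1-one
Product: 5 (3R,4R)-4-(tert-butyldimethylsilyloxy)-3-ethenyl-3-methyl-1-(trimethylsilyloxy)cyclohex-1-ene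
Conditions: CH2=CHMgBr, CuBr·SMe2 (cat.), TMSCl, HMPA, THF, −78 °C; Et3N
Reagents that add atoms: vinylmagnesium bromide C=C[Mg]Br; chlorotrimethylsilane C[Si](C)(C)Cl
Why: TMSCl-accelerated copper-catalysed conjugate addition; the vinyl group enters C10 anti to the pseudoaxial γ-silyloxy group, which sets the quaternary centre (methyl cis to O1), and the enolate is trapped regiospecifically.

Step 5
Reactants: 5 (3R,4R)-4-(tert-butyldimethylsilyloxy)-3-ethenyl-3-methyl-1-(trimethylsilyloxy)cyclohex-1-ene
Product: 8 (3R,4R)-4-(tert-butyldimethylsilyloxy)-3-ethenyl-3-methyl-2-methylidenecyclohexan-1-one, via Mannich base 6 (not isolated), via methiodide 7 (not isolated)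
Conditions: Me2N+=CH2 I−, CH2Cl2, rt; aq NaHCO3 wash; MeI, Et2O, rt; DBU, CH2Cl2, rt
Reagents that add atoms: dimethyl(methylidene)ammonium iodide C=[N+](C)C.[I-]; iodomethane CI (into intermediate 7 only)
Why: Mannich reaction of the silyl enol ether at C5, then exhaustive methylation and E1cB elimination give the exocyclic enone; the C5 configuration of the Mannich base is erased.

Step 6
Reactants: 8 (3R,4R)-4-(tert-butyldimethylsilyloxy)-3-ethenyl-3-methyl-2-methylidenecyclohexan-1-one
Product: 10 (2R,3R,4R)-4-(tert-butyldimethylsilyloxy)-3-ethenyl-3-methyl-2-(3-methylbut-2-en-1-yl)cyclohexan-1-one, via bromomagnesium enolate 9 (not isolated)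
Conditions: Me2C=CHMgBr, CuBr·SMe2 (cat.), THF, −78 °C; then 2,6-di-tert-butyl-4-methylphenol, −78 °C; aq NH4Cl
Reagents that add atoms: (2-methylprop-1-en-1-yl)magnesium bromide CC(C)=C[Mg]Br
Why: Copper-catalysed 1,4-addition to the unhindered exocyclic enone completes the prenyl chain, and kinetic protonation of the enolate by the bulky phenol should occur on the α face, anti to the pseudoaxial C10 methyl (the other half-chair puts the silyloxy group axial and syn to the acid), so the prenyl group ends β, trans to the vinyl arm, which is also the more stable epimer.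

Step 7
Reactants: 10 (2R,3R,4R)-4-(tert-butyldimethylsilyloxy)-3-ethenyl-3-methyl-2-(3-methylbut-2-en-1-yl)cyclohexan-1-one
Product: 12 (2R,3R,4R)-4-(tert-butyldimethylsilyloxy)-3-(2-hydroxyethyl)-3-methyl-2-(3-methylbut-2-en-1-yl)cyclohexan-1-one, via pinacol boronate 11 (not isolated)
Conditions: [Ir(cod)Cl]2 (cat.), dppm, HBpin, CH2Cl2, rt; then NaBO3·4H2O, THF/H2O, rt
Reagents that add atoms: pinacolborane CC1(C)OBOC1(C)C (into intermediate 11 only); sodium perborate [Na+].[Na+].O[B-]1(O)OO[B-](O)(O)OO1
Why: Iridium-catalysed anti-Markovnikov hydroboration is selective for the monosubstituted vinyl group over the trisubstituted prenyl alkene and spares the hindered ketone, and the mild perborate oxidation should leave C5 unchanged.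

Step 8
Reactants: 12 (2R,3R,4R)-4-(tert-butyldimethylsilyloxy)-3-(2-hydroxyethyl)-3-methyl-2-(3-methylbut-2-en-1-yl)cyclohexan-1-one
Product: 13 2-[(1R,2R,6R)-6-(tert-butyldimethylsilyloxy)-1-methyl-2-(3-methylbut-2-en-1-yl)-3-oxocyclohexyl]acetaldehyde
Conditions: Dess–Martin periodinane, pyridine, CH2Cl2, 0 °C
Reagents that add atoms: none
Why: Buffered Dess–Martin oxidation of the primary alcohol gives the aldehyde without acid that could start a premature Prins reaction or epimerise C5.

Step 9
Reactants: 13 2-[(1R,2R,6R)-6-(tert-butyldimethylsilyloxy)-1-methyl-2-(3-methylbut-2-en-1-yl)-3-oxocyclohexyl]acetaldehyde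
Product: 14 1β-(tert-butyldimethylsilyloxy)-8α-hydroxy-15-noreudesm-11-en-4-one (5α-H, 7β-isopropenyl, 10β-methyl)
Conditions: Me2AlCl (2 equiv), CH2Cl2, −78 → −40 °C; aq Rochelle salt
Reagents that add atoms: none
Why: Me2AlCl activates the C8 aldehyde, C7 of the trisubstituted alkene bonds to C8 while an allylic methyl hydrogen passes to oxygen in a concerted type I carbonyl-ene reaction, and loss of methane from the aluminium alkoxide removes the proton that would open Prins side paths. The closest known reaction is the Lewis-acid cyclisation of citronellal to isopulegol. Ring B closes in a 6-exo-trig mode at the carbonyl through a chair transition state built on the trans-diequatorial C5 and C10 arms of ring A, so the trans ring fusion is already in place. At C8 the axial C10 methyl forbids an axial C–O–Al bond (1,3-diaxial), so the oxygen should be equatorial, that is 8α. At C7 the isopropylidene end sits equatorial, away from H5 and H9 and within reach of the oxygen for hydrogen transfer, which gives the 7β-isopropenyl group trans to the hydroxyl. The step needs aldehyde-over-ketone selectivity and no epimerisation at C5; the C4 ketone is more hindered and cannot reach the alkene through a six-membered ene array, and the low temperature and aprotic Lewis acid protect C5.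

Step 10
Reactants: 14 1β-(tert-butyldimethylsilyloxy)-8α-hydroxy-15-noreudesm-11-en-4-one
Product: 15 1β-(tert-butyldimethylsilyloxy)-8α-hydroxy-15-noreudesman-4-one
Conditions: H2 (1 atm), 10% Pd/C, EtOAc, rt
Reagents that add atoms: none
Why: Heterogeneous hydrogenation of the 1,1-disubstituted alkene; C11 is not stereogenic, and the ketone and silyl ether are inert.

Step 11
Reactants: 15 1β-(tert-butyldimethylsilyloxy)-8α-hydroxy-15-noreudesman-4-one
Product: 16 1β,8α-bis(tert-butyldimethylsilyloxy)-15-noreudesman-4-one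
Conditions: TBSOTf, 2,6-lutidine, CH2Cl2, −78 → 0 °C
Reagents that add atoms: tert-butyldimethylsilyl triflate CC(C)(C)[Si](C)(C)OS(=O)(=O)C(F)(F)F
Why: Silyl triflate with a hindered base protects the hindered equatorial C8 hydroxyl without enolising the ketone.

Step 12
Reactants: 16 1β,8α-bis(tert-butyldimethylsilyloxy)-15-noreudesman-4-one
Product: 17 1β,8α-bis(tert-butyldimethylsilyloxy)eudesm-4(15)-ene
Conditions: Ph3PCH3Br, KOt-Bu, toluene, 0 → 90 °C
Reagents that add atoms: methyltriphenylphosphonium bromide C[P+](c1ccccc1)(c1ccccc1)c1ccccc1.[Br-]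
Why: Wittig methylenation of the hindered C4 ketone with excess ylide at elevated temperature; the trans ring fusion is the thermodynamic one, so C5 should hold under the basic conditions.

Step 13
Reactants: 17 1β,8α-bis(tert-butyldimethylsilyloxy)eudesm-4(15)-ene
Product: 18 1β,8α-bis(tert-butyldimethylsilyloxy)eudesm-4(15)-en-3α-ol
Conditions: SeO2 (0.5 equiv), t-BuOOH, CH2Cl2, 0 °C → rt
Reagents that add atoms: tert-butyl hydroperoxide CC(C)(C)OO (terminal oxygen source, delivered through catalytic SeO2)
Why: Selenium dioxide allylic hydroxylation (ene reaction at C15 with removal of the axial C3–H, then [2,3]-shift) should prefer the secondary C3 over the hindered tertiary C5 and restore the exocyclic alkene; the axial 3α-alcohol is expected, and any 3β-epimer or enone is carried on because C3 is reset in steps 14 and 15.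

Step 14
Reactants: 18 1β,8α-bis(tert-butyldimethylsilyloxy)eudesm-4(15)-en-3α-ol
Product: 19 1β,8α-bis(tert-butyldimethylsilyloxy)eudesm-4(15)-en-3-one
Conditions: Dess–Martin periodinane, NaHCO3, CH2Cl2, 0 °C
Reagents that add atoms: none
Why: Buffered Dess–Martin oxidation of the allylic alcohol gives the α-methylene ketone without acid- or base-induced migration of the exocyclic double bond.

Step 15
Reactants: 19 1β,8α-bis(tert-butyldimethylsilyloxy)eudesm-4(15)-en-3-one
Product: 20 1β,8α-bis(tert-butyldimethylsilyloxy)eudesm-4(15)-en-3β-ol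
Conditions: NaBH4, CeCl3·7H2O, MeOH, −78 °C
Reagents that add atoms: none
Why: Luche 1,2-reduction; the small hydride should attack C3 axially from the unhindered α face of the rigid trans-decalin (the angular methyl is on the β face), giving the equatorial 3β-alcohol, while cerium suppresses conjugate reduction.

Step 16
Reactants: 21 caffeic acid
Product: 23 (E)-3-[3,4-bis(tert-butyldimethylsilyloxy)phenyl]acrylic acid, via tris-silyl caffeate 22 (not isolated)
Conditions: TBSCl, imidazole, DMF, rt; then AcOH/THF/H2O, rt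
Reagents that add atoms: tert-butyldimethylsilyl chloride CC(C)(C)[Si](C)(C)Cl
Why: Exhaustive silylation followed by selective hydrolysis of the labile silyl ester, which leaves the aryl silyl ethers in place.

Step 17
Reactants: 20 1β,8α-bis(tert-butyldimethylsilyloxy)eudesm-4(15)-en-3β-ol; 23 (E)-3-[3,4-bis(tert-butyldimethylsilyloxy)phenyl]acrylic acid
Product: 24 1β,8α-bis(tert-butyldimethylsilyloxy)eudesm-4(15)-en-3β-yl (E)-3-[3,4-bis(tert-butyldimethylsilyloxy)phenyl]acrylate
Conditions: DCC, DMAP (cat.), CH2Cl2, 0 °C → rt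
Reagents that add atoms: none
Why: Steglich esterification of the only free hydroxyl (equatorial, allylic) with retention at C3 and of the E-alkene.

Step 18
Reactants: 24 1β,8α-bis(tert-butyldimethylsilyloxy)eudesm-4(15)-en-3β-yl (E)-3-[3,4-bis(tert-butyldimethylsilyloxy)phenyl]acrylate
Product: 25 1β,8α-dihydroxyeudesm-4(15)-en-3β-yl (E)-3-(3,4-dihydroxyphenyl)acrylate (CNP0264533.1)
Conditions: HF·pyridine, pyridine, THF, 0 °C → rt, under argon
Reagents that add atoms: none
Why: Buffered fluoride desilylation removes the two aryl and two secondary silyl ethers without ester cleavage, acyl migration (O1 and O3 are locked diequatorial) or ionisation of the allylic ester.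

**Compound list**
1 | 2-methylcyclohex-2-en-1-one | CC1=CCCCC1=O | starting material
2 | (R)-2-methylcyclohex-2-en-1-ol | O[C@@H]1CCCC=C1C | intermediate
3 | (R)-tert-butyldimethyl[(2-methylcyclohex-2-en-1-yl)oxy]silane | CC(C)(C)[Si](C)(C)O[C@@H]1CCCC=C1C | intermediate
4 | (R)-4-(tert-butyldimethylsilyloxy)-3-methylcyclohex-2-en-1-one | CC(C)(C)[Si](C)(C)O[C@@H]1CCC(=O)C=C1C | intermediate
5 | (3R,4R)-4-(tert-butyldimethylsilyloxy)-3-ethenyl-3-methyl-1-(trimethylsilyloxy)cyclohex-1-ene (vinyl trans to OTBS) | C[Si](C)(C)OC1=C[C@@](C)(C=C)[C@H](O[Si](C)(C)C(C)(C)C)CC1 | intermediate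
6 | Mannich base: (3R,4R)-4-(tert-butyldimethylsilyloxy)-2-[(dimethylamino)methyl]-3-ethenyl-3-methylcyclohexan-1-one (C2 configuration immaterial, drawn as the expected epimer) | O=C1CC[C@@H](O[Si](C)(C)C(C)(C)C)[C@](C)(C=C)[C@@H]1CN(C)C | intermediate (not isolated)
7 | methiodide of 6 (trimethylammonium iodide) | O=C1CC[C@@H](O[Si](C)(C)C(C)(C)C)[C@](C)(C=C)[C@@H]1C[N+](C)(C)C.[I-] | intermediate (not isolated)
8 | (3R,4R)-4-(tert-butyldimethylsilyloxy)-3-ethenyl-3-methyl-2-methylidenecyclohexan-1-one | O=C1CC[C@@H](O[Si](C)(C)C(C)(C)C)[C@](C)(C=C)C1=C | intermediate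
9 | bromomagnesium enolate of 10 | Br[Mg]OC1=C(CC=C(C)C)[C@@](C)(C=C)[C@H](O[Si](C)(C)C(C)(C)C)CC1 | intermediate (not isolated)
10 | (2R,3R,4R)-4-(tert-butyldimethylsilyloxy)-3-ethenyl-3-methyl-2-(3-methylbut-2-en-1-yl)cyclohexan-1-one | O=C1CC[C@@H](O[Si](C)(C)C(C)(C)C)[C@](C)(C=C)[C@H]1CC=C(C)C | intermediate
11 | pinacol boronate of 12 (Bpin in place of OH) | O=C1CC[C@@H](O[Si](C)(C)C(C)(C)C)[C@](C)(CCB2OC(C)(C)C(C)(C)O2)[C@H]1CC=C(C)C | intermediate (not isolated)
12 | (2R,3R,4R)-4-(tert-butyldimethylsilyloxy)-3-(2-hydroxyethyl)-3-methyl-2-(3-methylbut-2-en-1-yl)cyclohexan-1-one | O=C1CC[C@@H](O[Si](C)(C)C(C)(C)C)[C@](C)(CCO)[C@H]1CC=C(C)C | intermediate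
13 | 2-[(1R,2R,6R)-6-(tert-butyldimethylsilyloxy)-1-methyl-2-(3-methylbut-2-en-1-yl)-3-oxocyclohexyl]acetaldehyde (key-step precursor) | O=C1CC[C@@H](O[Si](C)(C)C(C)(C)C)[C@](C)(CC=O)[C@H]1CC=C(C)C | intermediate
14 | 1β-(tert-butyldimethylsilyloxy)-8α-hydroxy-15-noreudesm-11-en-4-one (key-step product) | O=C1CC[C@@H](O[Si](C)(C)C(C)(C)C)[C@]2(C)C[C@H](O)[C@@H](C(C)=C)C[C@@H]12 | intermediate
15 | 1β-(tert-butyldimethylsilyloxy)-8α-hydroxy-15-noreudesman-4-one | O=C1CC[C@@H](O[Si](C)(C)C(C)(C)C)[C@]2(C)C[C@H](O)[C@@H](C(C)C)C[C@@H]12 | intermediate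
16 | 1β,8α-bis(tert-butyldimethylsilyloxy)-15-noreudesman-4-one | O=C1CC[C@@H](O[Si](C)(C)C(C)(C)C)[C@]2(C)C[C@H](O[Si](C)(C)C(C)(C)C)[C@@H](C(C)C)C[C@@H]12 | intermediate
17 | 1β,8α-bis(tert-butyldimethylsilyloxy)eudesm-4(15)-ene | C=C1CC[C@@H](O[Si](C)(C)C(C)(C)C)[C@]2(C)C[C@H](O[Si](C)(C)C(C)(C)C)[C@@H](C(C)C)C[C@@H]12 | intermediate
18 | 1β,8α-bis(tert-butyldimethylsilyloxy)eudesm-4(15)-en-3α-ol | C=C1[C@H](O)C[C@@H](O[Si](C)(C)C(C)(C)C)[C@]2(C)C[C@H](O[Si](C)(C)C(C)(C)C)[C@@H](C(C)C)C[C@@H]12 | intermediate
19 | 1β,8α-bis(tert-butyldimethylsilyloxy)eudesm-4(15)-en-3-one | C=C1C(=O)C[C@@H](O[Si](C)(C)C(C)(C)C)[C@]2(C)C[C@H](O[Si](C)(C)C(C)(C)C)[C@@H](C(C)C)C[C@@H]12 | intermediate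
20 | 1β,8α-bis(tert-butyldimethylsilyloxy)eudesm-4(15)-en-3β-ol | C=C1[C@@H](O)C[C@@H](O[Si](C)(C)C(C)(C)C)[C@]2(C)C[C@H](O[Si](C)(C)C(C)(C)C)[C@@H](C(C)C)C[C@@H]12 | intermediate
21 | caffeic acid | OC(=O)/C=C/c1ccc(O)c(O)c1 | starting material
22 | tert-butyldimethylsilyl (E)-3-[3,4-bis(tert-butyldimethylsilyloxy)phenyl]acrylate | CC(C)(C)[Si](C)(C)OC(=O)/C=C/c1ccc(O[Si](C)(C)C(C)(C)C)c(O[Si](C)(C)C(C)(C)C)c1 | intermediate (not isolated)
23 | (E)-3-[3,4-bis(tert-butyldimethylsilyloxy)phenyl]acrylic acid | OC(=O)/C=C/c1ccc(O[Si](C)(C)C(C)(C)C)c(O[Si](C)(C)C(C)(C)C)c1 | intermediate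
24 | 1β,8α-bis(tert-butyldimethylsilyloxy)eudesm-4(15)-en-3β-yl (E)-3-[3,4-bis(tert-butyldimethylsilyloxy)phenyl]acrylate | C=C1[C@@H](OC(=O)/C=C/c2ccc(O[Si](C)(C)C(C)(C)C)c(O[Si](C)(C)C(C)(C)C)c2)C[C@@H](O[Si](C)(C)C(C)(C)C)[C@]2(C)C[C@H](O[Si](C)(C)C(C)(C)C)[C@@H](C(C)C)C[C@@H]12 | intermediate
25 | 1β,8α-dihydroxyeudesm-4(15)-en-3β-yl (E)-3-(3,4-dihydroxyphenyl)acrylate | C=C1[C@@H](OC(=O)/C=C/c2ccc(O)c(O)c2)C[C@@H](O)[C@]2(C)C[C@H](O)[C@@H](C(C)C)C[C@@H]12 | target

**Step count**
Total: 18 steps. Longest linear sequence: 17 steps (steps 1–15, 17, 18); step 16 is a one-step side branch.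

**Steps most likely to fail**

1. Step 6: poor facial selectivity in the protonation at C5, or later epimerisation, would give the epimer with cis arms, which cannot close ring B with the required C7/C8 configuration. The fallback removes the C5 stereocentre from the precursor and sets it in the rigid bicycle. It sets out from 8. The isobutenyl-copper addition is run as in step 6, but the enolate is trapped with TBSCl/HMPA to give the tetrasubstituted tert-butyldimethylsilyl enol ether F1. Iridium-catalysed hydroboration gives the pinacol boronate F2 and perborate oxidation the primary alcohol F3. Pyridine-buffered Dess–Martin oxidation gives the enol ether aldehyde F4, in which C5 is sp2. Me2AlCl at −78 °C then closes ring B to the bicyclic enol ether alcohol F5, with C7 and C8 controlled by the axial C10 methyl as in step 9. TBAF/AcOH at 0 °C cleaves the enol silyl ether before the hindered C1 ether, and the enol is protonated at C5 from the α face, where the trans-fused ketone is both the kinetic and the thermodynamic product. The fallback comes back to the route at 14.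

2. Step 9: the concerted ene path may be diverted into stepwise Prins chemistry (double-bond isomers, chloride capture at C11), with incomplete hydrogen transfer. The fallback makes the stepwise path deliberate. It sets out from 13. SnCl4 in CH2Cl2 at −78 °C should give, through the same chair, Prins cyclisation with chloride capture to the tertiary chloride 1β-(tert-butyldimethylsilyloxy)-11-chloro-8α-hydroxy-15-noreudesman-4-one F6. Radical dechlorination with Bu3SnH/AIBN in toluene at 80 °C then gives the isopropyl compound directly. The fallback comes back to the route at 15.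

3. Step 13: the allylic oxidation may attack the tertiary C5–H instead of C3, or stall on the hindered alkene. The fallback puts the oxygen on C3 through the kinetic enolate before the methylene is made. It sets out from 16. LDA at −78 °C (deprotonation at C3, the ring-fusion C5–H being hindered) and 2-(phenylsulfonyl)-3-phenyloxaziridine give the 3α-hydroxy ketone F7 (axial attack from the α face). TESCl/imidazole gives the triethylsilyl ether F8. Non-basic methylenation with dimethyltitanocene in toluene at 70 °C gives the methylene compound F9, and PPTS in MeOH removes the triethylsilyl group selectively. The fallback comes back to the route at 18.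

**Further compounds**
F1 | step 6 | (3R,4R)-1,4-bis(tert-butyldimethylsilyloxy)-3-ethenyl-3-methyl-2-(3-methylbut-2-en-1-yl)cyclohex-1-ene | CC(C)(C)[Si](C)(C)OC1=C(CC=C(C)C)[C@@](C)(C=C)[C@H](O[Si](C)(C)C(C)(C)C)CC1
F2 | step 6 | pinacol boronate of F3 (Bpin in place of OH) | CC(C)(C)[Si](C)(C)OC1=C(CC=C(C)C)[C@@](C)(CCB2OC(C)(C)C(C)(C)O2)[C@H](O[Si](C)(C)C(C)(C)C)CC1
F3 | step 6 | 2-[(1R,6R)-3,6-bis(tert-butyldimethylsilyloxy)-1-methyl-2-(3-methylbut-2-en-1-yl)cyclohex-2-en-1-yl]ethanol | CC(C)(C)[Si](C)(C)OC1=C(CC=C(C)C)[C@@](C)(CCO)[C@H](O[Si](C)(C)C(C)(C)C)CC1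
F4 | step 6 | 2-[(1R,6R)-3,6-bis(tert-butyldimethylsilyloxy)-1-methyl-2-(3-methylbut-2-en-1-yl)cyclohex-2-en-1-yl]acetaldehyde | CC(C)(C)[Si](C)(C)OC1=C(CC=C(C)C)[C@@](C)(CC=O)[C@H](O[Si](C)(C)C(C)(C)C)CC1
F5 | step 6 | 1β,4-bis(tert-butyldimethylsilyloxy)-15-noreudesma-4,11-dien-8α-ol (7β-isopropenyl) | C1(O[Si](C)(C)C(C)(C)C)CC[C@@H](O[Si](C)(C)C(C)(C)C)[C@]2(C)C[C@H](O)[C@@H](C(C)=C)CC=12
F6 | step 9 | 1β-(tert-butyldimethylsilyloxy)-11-chloro-8α-hydroxy-15-noreudesman-4-one | O=C1CC[C@@H](O[Si](C)(C)C(C)(C)C)[C@]2(C)C[C@H](O)[C@@H](C(C)(C)Cl)C[C@@H]12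
F7 | step 13 | 1β,8α-bis(tert-butyldimethylsilyloxy)-3α-hydroxy-15-noreudesman-4-one | O=C1[C@H](O)C[C@@H](O[Si](C)(C)C(C)(C)C)[C@]2(C)C[C@H](O[Si](C)(C)C(C)(C)C)[C@@H](C(C)C)C[C@@H]12
F8 | step 13 | 1β,8α-bis(tert-butyldimethylsilyloxy)-3α-(triethylsilyloxy)-15-noreudesman-4-one | O=C1[C@H](O[Si](CC)(CC)CC)C[C@@H](O[Si](C)(C)C(C)(C)C)[C@]2(C)C[C@H](O[Si](C)(C)C(C)(C)C)[C@@H](C(C)C)C[C@@H]12
F9 | step 13 | 1β,8α-bis(tert-butyldimethylsilyloxy)-3α-(triethylsilyloxy)eudesm-4(15)-ene | C=C1[C@H](O[Si](CC)(CC)CC)C[C@@H](O[Si](C)(C)C(C)(C)C)[C@]2(C)C[C@H](O[Si](C)(C)C(C)(C)C)[C@@H](C(C)C)C[C@@H]12
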